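## Strategy

- **Cuts (numbering of bicyclo[3.2.1]oct-3-ene-2,8-dione; ring A = C1–C2–C3–C4–C5–C8):** first the four phenolic O–H bonds (carried as silyl ethers), then the C4–C(vinyl) bond of the 4-hydroxystyryl arm (β-bromoenone plus alkenylboronate), then together the C5–C6 and C1–C7 bonds.
- **Enabling feature:** ring A is the diketo tautomer of a resorcinol substituted at its 5-position; its carbons C1 and C5, on either side of the C8 carbonyl, are spanned by C7 and C6, the two benzylic sp3 carbons of a resveratrol-type stilbene, so the cyclopentanone C1–C7–C6–C5–C8 is what a phenoxonium ion and an (E)-stilbene give in a dearomative [5+2].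
- **Forward order:** ring A is bought as an arene (3-bromo-5-methoxyphenol); its dearomatisation and the closure of the cyclopentanone happen in one operation and give the bicycle, then the styryl chain is joined at the bromine-bearing enone carbon and the silyl groups are removed.
- **Stereochemistry:** all four centres arise in the [5+2]: C6/C7 are trans from the (E)-alkene, C1/C5 follow from the bridge, the 7-aryl group is endo from a stacked transition state, and the absolute sense comes from a chiral aryl-λ3-iodane bound to the phenol oxygen.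

Key step: step 2

Assumption: one of the two antipodes of the lactamide iodane diacetate (made beforehand from the commercial iodoarene with peracetic acid) is taken to give the enantiomer shown; a test reaction shows which is to be used.

## Route

Step 1
Reactants: 1 resveratrol [(E)-3,4',5-trihydroxystilbene]
Product: 2 (E)-3,4',5-tris(tert-butyldimethylsilyloxy)stilbene
Conditions: TBSCl (3.6 equiv), imidazole (7 equiv), DMF, 0 °C → rt
Reagents that add atoms: tert-butyldimethylsilyl chloride, CC(C)(C)[Si](C)(C)Cl
Why: Imidazole-promoted O-silylation of phenols; the three silyl ethers mask every free phenol of the stilbene so that the oxidant of step 2 can engage only the phenol of 3, and they keep both aryl rings electron-rich.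

Step 2
Reactants: 2 (E)-3,4',5-tris(tert-butyldimethylsilyloxy)stilbene; 3 3-bromo-5-methoxyphenol
Product: 7 (1R,5R,6S,7S)-4-bromo-6-[3,5-bis(tert-butyldimethylsilyloxy)phenyl]-7-[4-(tert-butyldimethylsilyloxy)phenyl]bicyclo[3.2.1]oct-3-ene-2,8-dione, via aryloxy-λ3-iodane 4 (not isolated), via dienone benzylic cation 5 (not isolated), via bicyclic oxocarbenium ion 6 (not isolated)
Conditions: 3 (1.0 equiv), 2 (2.0 equiv), C2-symmetric ArI(OAc)2 (1.1 equiv; Ar = 2,6-bis[1-(mesitylcarbamoyl)ethoxy]phenyl; the enantiomer selected to give (1R,5R,6S,7S)-7), CH2Cl2/(CF3)2CHOH 4:1, −60 → −40 °C; then cold aq NaHCO3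
Reagents that add atoms: none
Why: Proposed new method: the free hydroxyl of 3 displaces acetate on trivalent iodine to give 4, the stilbene carbon carrying the 3,5-bis(silyloxy)phenyl ring bonds to phenol carbon C2 (between C–O and C–Br) as the aryl iodide departs, the resulting cation 5 sits on the benzylic carbon next to the 4-silyloxyphenyl ring and is alkylated by phenol carbon C6 (the electron-rich terminus of the methyl enol ether conjugated to the new ketone), and the oxocarbenium ion 6 hands its methyl group to acetate, which leaves the enone carbonyl. Closest known reaction types are the cationic [5+2] cycloaddition of phenoxonium ions made from quinone monoketals or at an anode with (E)-aryl alkenes, which gives bicyclo[3.2.1]oct-3-ene-2,8-diones, and enantioselective phenol dearomatisation by chiral aryl-λ3-iodanes; the combination, intermolecular and on a phenol without a para donor, is new. The only ring closed is the cyclopentanone C1–C7–C6–C5–C8 (bicycle numbering), by a five-membered cation–olefin closure in which the attacking enol-ether double bond stays outside the new ring (5-exo), and this closure also completes the seven-membered perimeter of the bicycle. C5 and C6 arise in the first bond formation and C7 in the ring closure: the absolute sense comes from the lactamide arms of the iodane held on the phenol oxygen next to C2, the 7-aryl group is endo because the cationic aryl ring stacks over the methoxydienone in a compact transition state, the 6-aryl group is then exo because the (E)-geometry is carried into the trans C6/C7 relation by a closure faster than bond rotation, and C1 is dictated by the bridge, which can only close cis. The step needs attack at a bromine-flanked ring carbon instead of the carbon between the two oxygens (the latter is the more hindered, and attack at C2 or at the para carbon C4 converges on one constitution because the ring is 1,3-dioxygenated), closure through carbon instead of oxygen (cold, non-acidic kinetic conditions hold back the dihydrobenzofuran pathway and acid-driven rearrangement), and oxidation of 3 alone (2 has no free phenol, no peracid is present to epoxidise it, and the C–Br bond is inert).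

Step 3
Reactants: 8 4-hydroxybenzaldehyde
Product: 9 4-(tert-butyldimethylsilyloxy)benzaldehyde
Conditions: TBSCl (1.2 equiv), imidazole (2.5 equiv), CH2Cl2, rt
Reagents that add atoms: tert-butyldimethylsilyl chloride, CC(C)(C)[Si](C)(C)Cl
Why: Imidazole-promoted silylation of a phenol; the aldehyde is untouched and the phenol is masked against the strong base of step 4.

Step 4
Reactants: 9 4-(tert-butyldimethylsilyloxy)benzaldehyde
Product: 11 2-[(E)-2-[4-(tert-butyldimethylsilyloxy)phenyl]ethenyl]-4,4,5,5-tetramethyl-1,3,2-dioxaborolane, via lithium alkoxide adduct 10 (not isolated)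
Conditions: CH2(Bpin)2 (1.2 equiv), lithium 2,2,6,6-tetramethylpiperidide (1.2 equiv), THF, 0 °C; then 9, −78 °C → rt; aq NH4Cl
Reagents that add atoms: bis[(pinacolato)boryl]methane, CC1(C)OB(CB2OC(C)(C)C(C)(C)O2)OC1(C)C
Why: Boron–Wittig olefination: the α,α-diboryl carbanion adds to the non-enolisable aldehyde and syn elimination of a boron–oxygen unit from adduct 10 gives the alkenylboronate, (E) because aryl and the remaining boryl group lie anti in the four-membered oxaborate.

Step 5
Reactants: 7 (1R,5R,6S,7S)-4-bromo-6-[3,5-bis(tert-butyldimethylsilyloxy)phenyl]-7-[4-(tert-butyldimethylsilyloxy)phenyl]bicyclo[3.2.1]oct-3-ene-2,8-dione; 11 2-[(E)-2-[4-(tert-butyldimethylsilyloxy)phenyl]ethenyl]-4,4,5,5-tetramethyl-1,3,2-dioxaborolane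
Product: 12 (1R,5S,6S,7S)-6-[3,5-bis(tert-butyldimethylsilyloxy)phenyl]-7-[4-(tert-butyldimethylsilyloxy)phenyl]-4-[(E)-2-[4-(tert-butyldimethylsilyloxy)phenyl]ethenyl]bicyclo[3.2.1]oct-3-ene-2,8-dione
Conditions: PdCl2(dppf) (5 mol %), K3PO4 (2 equiv), degassed THF/H2O 20:1, rt → 35 °C
Reagents that add atoms: none
Why: Suzuki–Miyaura coupling; the β-bromoenone adds readily to zerovalent palladium at low temperature, alkene geometry is retained, and no stereocentre is at risk because both α-carbons are bridgeheads that cannot enolise (the descriptor at C5 changes only because bromine is replaced by carbon).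

Step 6
Reactants: 12 (1R,5S,6S,7S)-6-[3,5-bis(tert-butyldimethylsilyloxy)phenyl]-7-[4-(tert-butyldimethylsilyloxy)phenyl]-4-[(E)-2-[4-(tert-butyldimethylsilyloxy)phenyl]ethenyl]bicyclo[3.2.1]oct-3-ene-2,8-dione
Product: 13 (1R,5S,6S,7S)-6-(3,5-dihydroxyphenyl)-7-(4-hydroxyphenyl)-4-[(E)-2-(4-hydroxyphenyl)ethenyl]bicyclo[3.2.1]oct-3-ene-2,8-dione (CNP0288448.1)
Conditions: HF·pyridine (excess), pyridine, THF, 0 °C → rt; pH 7 phosphate buffer
Reagents that add atoms: none
Why: Fluoride-driven cleavage of the four aryl silyl ethers under buffered, weakly acidic conditions; no phenoxide is formed, so the non-enolisable bridged 1,3-diketone and the C1–C7 bond are spared and no stereocentre is touched.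

## Compound list

1 | resveratrol, (E)-3,4',5-trihydroxystilbene | Oc1ccc(/C=C/c2cc(O)cc(O)c2)cc1 | starting material
2 | (E)-3,4',5-tris(tert-butyldimethylsilyloxy)stilbene | CC(C)(C)[Si](C)(C)Oc1ccc(/C=C/c2cc(O[Si](C)(C)C(C)(C)C)cc(O[Si](C)(C)C(C)(C)C)c2)cc1 | intermediate
3 | 3-bromo-5-methoxyphenol | COc1cc(O)cc(Br)c1 | starting material
4 | acetoxy(3-bromo-5-methoxyphenoxy){2,6-bis[1-(mesitylcarbamoyl)ethoxy]phenyl}-λ3-iodane (not isolated; one enantiomer, lactamide arms drawn without their configuration) | COc1cc(Br)cc(OI(OC(C)=O)c2c(OC(C)C(=O)Nc3c(C)cc(C)cc3C)cccc2OC(C)C(=O)Nc2c(C)cc(C)cc2C)c1 | intermediate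
5 | 5-bromo-3-methoxycyclohexa-2,4-dienone carrying at C6 the 1-[3,5-bis(silyloxy)phenyl]-2-[4-(silyloxy)phenyl]ethyl cation, charge on the benzylic carbon next to the 4-silyloxyphenyl ring (not isolated) | BrC1=CC(OC)=CC(=O)[C@H]1[C@@H](c1cc(O[Si](C)(C)C(C)(C)C)cc(O[Si](C)(C)C(C)(C)C)c1)[CH+]c1ccc(O[Si](C)(C)C(C)(C)C)cc1 | intermediate
6 | O-methyl oxocarbenium ion of 7, methyl on the C2 oxygen (not isolated) | C[O+]=C1C=C(Br)[C@H]2C(=O)[C@@H]1[C@@H](c1ccc(O[Si](C)(C)C(C)(C)C)cc1)[C@@H]2c1cc(O[Si](C)(C)C(C)(C)C)cc(O[Si](C)(C)C(C)(C)C)c1 | intermediate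
7 | (1R,5R,6S,7S)-4-bromo-6-[3,5-bis(tert-butyldimethylsilyloxy)phenyl]-7-[4-(tert-butyldimethylsilyloxy)phenyl]bicyclo[3.2.1]oct-3-ene-2,8-dione; 6-aryl exo (toward C8), 7-aryl endo (toward the enone bridge), aryl groups trans | O=C1C=C(Br)[C@H]2C(=O)[C@@H]1[C@@H](c1ccc(O[Si](C)(C)C(C)(C)C)cc1)[C@@H]2c1cc(O[Si](C)(C)C(C)(C)C)cc(O[Si](C)(C)C(C)(C)C)c1 | intermediate
8 | 4-hydroxybenzaldehyde | O=Cc1ccc(O)cc1 | starting material
9 | 4-(tert-butyldimethylsilyloxy)benzaldehyde | O=Cc1ccc(O[Si](C)(C)C(C)(C)C)cc1 | intermediate
10 | lithium 1-[4-(tert-butyldimethylsilyloxy)phenyl]-2,2-bis(4,4,5,5-tetramethyl-1,3,2-dioxaborolan-2-yl)ethanolate, racemic (not isolated) | [Li]OC(c1ccc(O[Si](C)(C)C(C)(C)C)cc1)C(B1OC(C)(C)C(C)(C)O1)B1OC(C)(C)C(C)(C)O1 | intermediate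
11 | 2-[(E)-2-[4-(tert-butyldimethylsilyloxy)phenyl]ethenyl]-4,4,5,5-tetramethyl-1,3,2-dioxaborolane | CC1(C)OB(/C=C/c2ccc(O[Si](C)(C)C(C)(C)C)cc2)OC1(C)C | intermediate
12 | (1R,5S,6S,7S)-6-[3,5-bis(tert-butyldimethylsilyloxy)phenyl]-7-[4-(tert-butyldimethylsilyloxy)phenyl]-4-[(E)-2-[4-(tert-butyldimethylsilyloxy)phenyl]ethenyl]bicyclo[3.2.1]oct-3-ene-2,8-dione | O=C1C=C(/C=C/c2ccc(O[Si](C)(C)C(C)(C)C)cc2)[C@H]2C(=O)[C@@H]1[C@@H](c1ccc(O[Si](C)(C)C(C)(C)C)cc1)[C@@H]2c1cc(O[Si](C)(C)C(C)(C)C)cc(O[Si](C)(C)C(C)(C)C)c1 | intermediate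
13 | (1R,5S,6S,7S)-6-(3,5-dihydroxyphenyl)-7-(4-hydroxyphenyl)-4-[(E)-2-(4-hydroxyphenyl)ethenyl]bicyclo[3.2.1]oct-3-ene-2,8-dione, CNP0288448.1 | O=C1C=C(/C=C/c2ccc(O)cc2)[C@H]2C(=O)[C@@H]1[C@@H](c1ccc(O)cc1)[C@@H]2c1cc(O)cc(O)c1 | target

## Count and risks

Total step count: 6. Longest linear sequence: 4 steps (1 → 2 → 7 → 12 → 13; the branch 8 → 9 → 11 → 12 → 13 is equally long).

**Steps most likely to fail**

(a) Step 2, the one step beyond known chemistry.
What may go wrong: the first carbon–carbon bond may form at the ring carbon between the two oxygens; the ortho-dienone may lose a proton and re-aromatise before the second bond forms; the cation may close through oxygen to a dihydrobenzofuran; or enantioface control by the iodane may be weak.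
Fallback: it uses only known reaction types, sets out from 3 and 2 and comes back at 12; it pays for reliability with a third ring oxygen, which activates the arene as a quinone and is removed afterwards, and with a resolution. 3 is oxidised at its free para position with (KSO3)2NO (KH2PO4 buffer, water/acetone; Teuber oxidation) to 2-bromo-6-methoxy-1,4-benzoquinone F1. F1 and 2 are combined with TiCl4/Ti(OiPr)4 in CH2Cl2 at −78 °C, the known Lewis acid-promoted [5+2] cycloaddition of 2-alkoxy-1,4-benzoquinones with (E)-aryl alkenes: the stilbene carbon remote from the 4-silyloxyphenyl ring adds to the unsubstituted quinone carbon next to C–Br, the methyl enol ether carbon closes the five-membered ring, and loss of the methyl group should leave racemic 4-bromo-3-hydroxy-6-[3,5-bis(tert-butyldimethylsilyloxy)phenyl]-7-[4-(tert-butyldimethylsilyloxy)phenyl]bicyclo[3.2.1]oct-3-ene-2,8-dione F2. Suzuki–Miyaura coupling of F2 with 11 under the conditions of step 5 should give the racemic 3-hydroxy analogue of 12 F3. The enolic hydroxyl is converted into the racemic enol triflate F4 (Tf2O, pyridine, CH2Cl2, −78 °C), and palladium-catalysed formate reduction (Pd(OAc)2, PPh3, HCO2H, Et3N, DMF, 60 °C) removes the triflate to give racemic 12. 12 is then separated from the mirror-image tetrakis-silyl ether F5 by preparative chromatography on a chiral stationary phase.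

(b) Step 5.
What may go wrong: under aqueous base the aryl silyl ethers may be cleaved; the phenoxide of the 7-aryl group may then expel the diketone carbon C1 (retro-Michael opening with aromatisation of ring A); hydroxide may open the non-enolisable bridged 1,3-diketone; or the alkenylboronate may protodeboronate.
Fallback: it avoids boron and aqueous base, sets out from 9 and 7 and comes back at 12. 9 is methylenated (Ph3PCH3Br, KOtBu, THF, 0 °C; Wittig reaction) to 4-(tert-butyldimethylsilyloxy)styrene F6. 7 is joined to F6 in a Heck–Mizoroki reaction (Pd(OAc)2, P(o-tol)3, Et3N, MeCN, 70 °C): the alkenylpalladium from the β-bromoenone adds to the terminal carbon of the styrene and syn β-hydride elimination should give the (E)-diene 12.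

(c) Step 6.
What may go wrong: during the exposure to HF needed for four aryl silyl ethers the C1–C7 bond may ionise (benzylic cation stabilised by the freed para-hydroxyl) and the skeleton may drift to a dihydrobenzofuran or an aromatised resorcinol; or cleavage may stop at partly silylated material.
Fallback: it never exposes free phenols to acid or to a lasting base, sets out from 12 and comes back at 13. Fluoride-induced desilylation in the presence of Ac2O (CsF, Ac2O, DMF, 0 °C) traps each phenoxide as it forms and should give the tetraacetate of 13 F7. The aryl acetates are then removed by NH4OAc-catalysed methanolysis in aqueous MeOH at room temperature, a neutral method for aryl acetates, to give 13.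

## Further compounds

F1 | step 2 | 2-bromo-6-methoxy-1,4-benzoquinone | COC1=CC(=O)C=C(Br)C1=O
F2 | step 2 | racemic 4-bromo-3-hydroxy-6-[3,5-bis(tert-butyldimethylsilyloxy)phenyl]-7-[4-(tert-butyldimethylsilyloxy)phenyl]bicyclo[3.2.1]oct-3-ene-2,8-dione, relative configuration as in 7 (one enantiomer drawn) | O=C1C(O)=C(Br)[C@H]2C(=O)[C@@H]1[C@@H](c1ccc(O[Si](C)(C)C(C)(C)C)cc1)[C@@H]2c1cc(O[Si](C)(C)C(C)(C)C)cc(O[Si](C)(C)C(C)(C)C)c1
F3 | step 2 | racemic 3-hydroxy analogue of 12 (one enantiomer drawn) | O=C1C(O)=C(/C=C/c2ccc(O[Si](C)(C)C(C)(C)C)cc2)[C@H]2C(=O)[C@@H]1[C@@H](c1ccc(O[Si](C)(C)C(C)(C)C)cc1)[C@@H]2c1cc(O[Si](C)(C)C(C)(C)C)cc(O[Si](C)(C)C(C)(C)C)c1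
F4 | step 2 | racemic 3-(trifluoromethanesulfonyloxy) analogue of 12 (one enantiomer drawn) | O=C1C(OS(=O)(=O)C(F)(F)F)=C(/C=C/c2ccc(O[Si](C)(C)C(C)(C)C)cc2)[C@H]2C(=O)[C@@H]1[C@@H](c1ccc(O[Si](C)(C)C(C)(C)C)cc1)[C@@H]2c1cc(O[Si](C)(C)C(C)(C)C)cc(O[Si](C)(C)C(C)(C)C)c1
F5 | step 2 | (1S,5R,6R,7R)-enantiomer of 12 | O=C1C=C(/C=C/c2ccc(O[Si](C)(C)C(C)(C)C)cc2)[C@@H]2C(=O)[C@H]1[C@H](c1ccc(O[Si](C)(C)C(C)(C)C)cc1)[C@H]2c1cc(O[Si](C)(C)C(C)(C)C)cc(O[Si](C)(C)C(C)(C)C)c1
F6 | step 5 | 4-(tert-butyldimethylsilyloxy)styrene | C=Cc1ccc(O[Si](C)(C)C(C)(C)C)cc1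
F7 | step 6 | tetraacetate of 13 | O=C1C=C(/C=C/c2ccc(OC(C)=O)cc2)[C@H]2C(=O)[C@@H]1[C@@H](c1ccc(OC(C)=O)cc1)[C@@H]2c1cc(OC(C)=O)cc(OC(C)=O)c1
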